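**Assumptions (one line each):** (+)-Podocarpic acid is bought as the commercial resin-derived natural product; the reagents named in each step are given with SMILES there and are not numbered.

## Retrosynthetic overview
1. The target comes from a Pd(II)-catalysed [3,3] allylic acetate transposition of tertiary allylic acetate **11**. This step sets the 13E-alkene and the C15–OAc bond.
2. Compound **11** comes from vinylMgBr addition to the C13 methyl ketone **9**, then acetylation.
3. Ketone **9** comes from Wacker oxidation of vinyl **8**, which comes from Lindlar reduction of terminal alkyne **7**. Alkyne **7** comes from Wittig methylenation of the C8 ketone **6**; this forms the 8(17)-alkene.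
4. Keto-alkyne **6** comes from Eschenmoser–Tanabe fragmentation of the α,β-epoxy-13-ketone **5**, which opens podocarpane ring C. Compound **5** comes from the Birch product of O-methylpodocarpic acid.
5. No ring is formed. Rings A and B come intact from podocarpic acid, which supplies C4 (axial 19-CO2H), C5 and C10. C9 is set by protonation and equilibration.

## Route

**Step 1**
Reactants: **1** (+)-podocarpic acid (13-hydroxypodocarpa-8,11,13-trien-19-oic acid; 4β-CO2H, 5α-H, 10β-Me)
Product: **2** O-methylpodocarpic acid
Conditions: Me2SO4, aq. NaOH, rt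
Reagents that add atoms: dimethyl sulfate, COS(=O)(=O)OC
Why: The phenoxide is methylated selectively (Williamson-type O-methylation), while the neopentyl-type axial carboxylate is too hindered to alkylate. No stereocenter is touched.

**Step 2**
Reactants: **2**
Product: **3** 13-methoxypodocarpa-8(9),12-dien-19-oic acid (Birch enol ether)
Conditions: Li, NH3(l), THF, EtOH, −78 °C; NH4Cl quench
Reagents that add atoms: none
Why: Birch reduction leaves the electron-rich tetrasubstituted C8=C9 alkene and the enol ether, with sp3 carbons at C11 and C14. The lithium carboxylate is inert.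

**Step 3**
Reactants: **3**
Product: **4** 13-oxopodocarp-8(14)-en-19-oic acid (9α-H)
Conditions: 3 M HCl, MeOH, reflux
Reagents that add atoms: water, O
Why: Enol-ether hydrolysis followed by acid-catalysed conjugation gives the Δ8(14) enone. C9 is protonated from the α face, anti to the axial C20 methyl, which gives 9α-H.

**Step 4**
Reactants: **4**
Product: **5** 8,14-epoxy-13-oxopodocarpan-19-oic acid (C8/C14 epoxide diastereomers)
Conditions: 30% H2O2, NaOH, MeOH, 0 °C → rt
Reagents that add atoms: hydrogen peroxide, OO
Why: Weitz–Scheffer nucleophilic epoxidation of the enone. The epoxide stereochemistry is irrelevant because both carbons become sp or sp2 in the next step.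

**Step 5**
Reactants: **5**
Product: **6** 15,16,17-trinorlabd-13-yn-8-on-19-oic acid
Conditions: TsNHNH2, AcOH, CH2Cl2, 0 °C → rt
Reagents that add atoms: none (the hydrazide leaves as N2, TsH and H2O)
Why: Eschenmoser–Tanabe fragmentation of the epoxy-ketone tosylhydrazone cleaves C8–C14. This gives the C8 ketone and the terminal C13≡C14 alkyne, so C14 and C13 are already in place for the side chain.

**Step 6**
Reactants: **6**
Product: **7** 15,16-dinorlabda-8(17)-en-13-yn-19-oic acid
Conditions: Ph3PCH3Br, t-BuOK (4 equiv), toluene, 80 °C
Reagents that add atoms: methyltriphenylphosphonium bromide, C[P+](c1ccccc1)(c1ccccc1)c1ccccc1.[Br-]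
Why: Wittig methylenation installs C17. The basic medium equilibrates C9 (α to the ketone) to the natural 9α-H, which places C11 equatorial and gives the stable trans-decalin.

**Step 7**
Reactants: **7**
Product: **8** 15,16-dinorlabda-8(17),13-dien-19-oic acid
Conditions: H2 (1 atm), Lindlar catalyst, quinoline, EtOAc, rt
Reagents that add atoms: none
Why: Lindlar semihydrogenation converts the terminal alkyne to the vinyl group and leaves the 1,1-disubstituted exocyclic alkene untouched.

**Step 8**
Reactants: **8**
Product: **9** 15,16-dinorlabd-8(17)-en-13-on-19-oic acid (C13 methyl ketone)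
Conditions: PdCl2 (10 mol%), CuCl, O2, DMF/H2O, rt
Reagents that add atoms: water, O
Why: Tsuji–Wacker oxidation is Markovnikov-selective for the monosubstituted terminal alkene. It is much faster than reaction at the hindered exocyclic methylene.

**Step 9**
Reactants: **9**
Product: **10** labda-8(17),14-dien-13-ol-19-oic acid (C13 epimeric mixture)
Conditions: CH2=CHMgBr (3.5 equiv), THF, −78 → 0 °C; aq. NH4Cl
Reagents that add atoms: vinylmagnesium bromide, C=C[Mg]Br
Why: Grignard 1,2-addition to the unhindered methyl ketone builds the linalool-type tertiary allylic alcohol. The carboxylate is inert and the new C13 stereocenter is destroyed in Step 11.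

**Step 10**
Reactants: **10**
Product: **11** 13-acetoxylabda-8(17),14-dien-19-oic acid
Conditions: Ac2O, DMAP, Et3N, CH2Cl2, rt; then aq. NaHCO3/MeOH
Reagents that add atoms: acetic anhydride, CC(=O)OC(C)=O
Why: DMAP-catalysed acylation of the tertiary alcohol. Any transient mixed anhydride of the hindered C19 acid is hydrolysed in the work-up.

**Step 11**
Reactants: **11**
Product: **12** 15-acetoxyisocupressic acid (target)
Conditions: PdCl2(MeCN)2 (5 mol%), THF, rt
Reagents that add atoms: none
Why: Pd(II)-catalysed suprafacial [3,3]-sigmatropic acetate transposition of the tertiary allylic acetate to the primary one. The chair transition state puts the C12 chain equatorial, so the C13=C14 alkene forms as E.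

## Compound list
1 | (+)-podocarpic acid | OC(=O)[C@@]1(C)CCC[C@]2(C)c3ccc(O)cc3CC[C@@H]12 | starting material
2 | O-methylpodocarpic acid | OC(=O)[C@@]1(C)CCC[C@]2(C)c3ccc(OC)cc3CC[C@@H]12 | intermediate
3 | 13-methoxypodocarpa-8(9),12-dien-19-oic acid | OC(=O)[C@@]1(C)CCC[C@]2(C)C3=C(CC[C@@H]12)CC(OC)=CC3 | intermediate
4 | 13-oxopodocarp-8(14)-en-19-oic acid | OC(=O)[C@@]1(C)CCC[C@]2(C)[C@H]3CCC(=O)C=C3CC[C@@H]12 | intermediate
5 | 8,14-epoxy-13-oxopodocarpan-19-oic acid | OC(=O)[C@@]1(C)CCC[C@]2(C)[C@H]3CCC(=O)C4OC34CC[C@@H]12 | intermediate
6 | 15,16,17-trinorlabd-13-yn-8-on-19-oic acid | OC(=O)[C@@]1(C)CCC[C@]2(C)[C@@H](CCC#C)C(=O)CC[C@@H]12 | intermediate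
7 | 15,16-dinorlabda-8(17)-en-13-yn-19-oic acid | OC(=O)[C@@]1(C)CCC[C@]2(C)[C@@H](CCC#C)C(=C)CC[C@@H]12 | intermediate
8 | 15,16-dinorlabda-8(17),13-dien-19-oic acid | OC(=O)[C@@]1(C)CCC[C@]2(C)[C@@H](CCC=C)C(=C)CC[C@@H]12 | intermediate
9 | 15,16-dinorlabd-8(17)-en-13-on-19-oic acid | OC(=O)[C@@]1(C)CCC[C@]2(C)[C@@H](CCC(C)=O)C(=C)CC[C@@H]12 | intermediate
10 | labda-8(17),14-dien-13-ol-19-oic acid (C13 epimers) | OC(=O)[C@@]1(C)CCC[C@]2(C)[C@@H](CCC(C)(O)C=C)C(=C)CC[C@@H]12 | intermediate
11 | 13-acetoxylabda-8(17),14-dien-19-oic acid | OC(=O)[C@@]1(C)CCC[C@]2(C)[C@@H](CCC(C)(OC(C)=O)C=C)C(=C)CC[C@@H]12 | intermediate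
12 | 15-acetoxyisocupressic acid | C=C1CC[C@@H]2[C@](C)(CCC[C@]2(C)C(=O)O)[C@H]1CC/C(C)=C/COC(C)=O | target

## Totals
Total steps: 11. Longest linear sequence: 11 (all steps are linear from **1**).

## Three steps most likely to fail
1. **Step 8 (Wacker).** The exocyclic alkene may isomerise under Pd–H, or the oxidation may be unselective. Fallback: carboaluminate alkyne **7** (Me3Al, cat. Cp2ZrCl2, then paraformaldehyde) to give the (E)-allylic alcohol directly. Acetylating the primary alcohol with Ac2O/pyridine then gives the target and bypasses Steps 8–11.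
2. **Step 6 (Wittig).** The α-branched C8 ketone is hindered, and the free carboxylate lowers solubility and reactivity. Fallback: switch to Peterson olefination (Me3SiCH2MgCl, then KH) on ketone **6**, which replaces the phosphorus-ylide mechanism.
3. **Step 11 (Pd [3,3]).** The E/Z ratio may be poor, or the allylic cation may cyclise onto the exocyclic alkene. Fallback: ionisation-based Re2O7-catalysed 1,3-transposition of tertiary alcohol **10** to the primary alcohol, then Ac2O/pyridine acetylation. The E isomer would need to be separated from any Z.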